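The carbocycle is numbered C1 (=CH2), C2, C3, C4 (CHBr), C5 (CMe2), C6 (CH–CH2Ar), and everything rests on cutting C2–C3. The feature exploited is the exocyclic C1 methylene standing 1,4 to C4, which is flanked by quaternary C5. With C4 as ketone and an ester on C3, an oxidatively generated C3 radical closes the six-membered ring onto an isopropenyl group at C6. Loss of a methyl hydrogen leaves C1=CH2 in the same operation. The precursor is an acyclic (S)-β-keto ester bearing CMe2, the dimethyl-protected bromohydroquinone benzyl group and isopropenyl. A removable chlorine on C3 shields the product from re-oxidation. Iridium-catalysed allylation sets C6; reduction and inversion set C4.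

Key step: step 10

Assumption: the (Ra,R,R) ligand is taken to deliver the 3S ester 8 by the usual facial rule of this catalyst family; should the sense be opposite, the equally available mirror-image ligand is used and nothing else changes.

Step 1
Reactants: 1 1,4-dibromo-2,5-dimethoxybenzene; 2 allyl bromide
Product: 4 1-allyl-4-bromo-2,5-dimethoxybenzene, via aryllithium 3 (not isolated)
Conditions: n-BuLi (1.0 equiv), THF, −78 °C; then 2, −78 °C → rt
Reagents that add atoms: none
Why: Bromine–lithium exchange followed by SN2 allylation: the two C–Br bonds of 1 are equivalent, so one equivalent of n-BuLi at −78 °C should exchange only one of them, and the aryllithium, which has no ortho halogen and so cannot collapse to an aryne, is alkylated by 2 while the second bromine stays as the aryl bromine of the target.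

Step 2
Reactants: 4 1-allyl-4-bromo-2,5-dimethoxybenzene; 5 allyl methyl carbonate
Product: 6 (E)-4-(4-bromo-2,5-dimethoxyphenyl)but-2-en-1-yl methyl carbonate
Conditions: second-generation Grubbs catalyst (3 mol %), 5 (3 equiv), 1,4-benzoquinone (10 mol %), CH2Cl2, 40 °C
Reagents that add atoms: none
Why: Olefin cross-metathesis of an allylarene with an allylic ester-type partner, two unhindered terminal alkenes, is steered to the cross product by excess 5 and loss of ethene and should settle on the more stable E alkene, with benzoquinone suppressing hydride-mediated migration of the double bond towards the arene.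

Step 3
Reactants: 6 (E)-4-(4-bromo-2,5-dimethoxyphenyl)but-2-en-1-yl methyl carbonate; 7 1-methoxy-2-methyl-1-(trimethylsilyloxy)propene
Product: 8 methyl (3S)-3-(4-bromo-2,5-dimethoxybenzyl)-2,2-dimethylpent-4-enoate
Conditions: [Ir(cod)Cl]2 (2 mol %), (Ra,R,R)-O,O′-(1,1′-binaphthyl-2,2′-diyl)-N,N-bis(1-phenylethyl)phosphoramidite (4 mol %), n-PrNH2 pre-activation, 7 (2 equiv), THF, rt
Reagents that add atoms: none
Why: Iridium-catalysed asymmetric allylic alkylation with a silyl ketene acetal: the cyclometalated iridium phosphoramidite complex ionises 6, the methyl carbonate anion loses CO2 and desilylates 7, and the ester enolate attacks the substituted allyl terminus opposite to the metal, so the branched product forms and the ligand alone sets C6 (3S in 8).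

Step 4
Reactants: 8 methyl (3S)-3-(4-bromo-2,5-dimethoxybenzyl)-2,2-dimethylpent-4-enoate
Product: 9 methyl (3R)-3-(4-bromo-2,5-dimethoxybenzyl)-2,2-dimethyl-4-oxopentanoate
Conditions: PdCl2 (10 mol %), CuCl (1 equiv), O2 (1 atm), DMF/H2O, rt
Reagents that add atoms: water, O
Why: Tsuji–Wacker oxidation, the standard conversion of an allylated ester into a 1,4-dicarbonyl compound: divalent palladium activates the monosubstituted alkene, water attacks the internal carbon, CuCl and O2 turn the palladium over, and the neutral medium leaves the now α-carbonyl C6 centre unchanged (the descriptor becomes R only because acetyl outranks the quaternary carbon).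

Step 5
Reactants: 9 methyl (3R)-3-(4-bromo-2,5-dimethoxybenzyl)-2,2-dimethyl-4-oxopentanoate
Product: 10 methyl (3S)-3-(4-bromo-2,5-dimethoxybenzyl)-2,2,4-trimethylpent-4-enoate
Conditions: Zn, CH2Br2, TiCl4, THF, −40 → 5 °C (aged); then 9, CH2Cl2, 0 °C → rt
Reagents that add atoms: dibromomethane, BrCBr
Why: Takai–Lombardo methylenation: the non-basic titanium–zinc methylene reagent converts the ketone into the isopropenyl group without enolising it, which avoids both epimerisation at C6 and base-induced ring closure of the methyl ketone onto the ester, and it leaves the hindered ester and the aryl bromide alone.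

Step 6
Reactants: 10 methyl (3S)-3-(4-bromo-2,5-dimethoxybenzyl)-2,2,4-trimethylpent-4-enoate
Product: 11 (3S)-3-(4-bromo-2,5-dimethoxybenzyl)-2,2,4-trimethylpent-4-enal
Conditions: i-Bu2AlH (1.1 equiv), toluene, −78 °C; MeOH, then aq potassium sodium tartrate
Reagents that add atoms: none
Why: Partial reduction of an ester with i-Bu2AlH: the crowded tetrahedral aluminium hemiacetal next to the quaternary carbon should persist at −78 °C and collapse to the aldehyde only on quenching, and the aldehyde has no α-hydrogen to lose.

Step 7
Reactants: 11 (3S)-3-(4-bromo-2,5-dimethoxybenzyl)-2,2,4-trimethylpent-4-enal; 12 methyl acetate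
Product: 14 methyl (5S)-5-(4-bromo-2,5-dimethoxybenzyl)-3-hydroxy-4,4,6-trimethylhept-6-enoate (C3 epimers), via lithium enolate 13 (not isolated)
Conditions: LiN(i-Pr)2, 12, THF, −78 °C; then 11, −78 °C; AcOH quench
Reagents that add atoms: none
Why: Aldol addition of a preformed lithium ester enolate to a non-enolisable aldehyde is chosen over a direct Claisen condensation because ester 10 is too shielded for enolate attack whereas the aldehyde is not, and the new carbinol centre forms as an inconsequential epimer mixture that step 8 removes.

Step 8
Reactants: 14 methyl (5S)-5-(4-bromo-2,5-dimethoxybenzyl)-3-hydroxy-4,4,6-trimethylhept-6-enoate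
Product: 15 methyl (5S)-5-(4-bromo-2,5-dimethoxybenzyl)-4,4,6-trimethyl-3-oxohept-6-enoate
Conditions: Dess–Martin periodinane (1.2 equiv), CH2Cl2, 0 °C → rt
Reagents that add atoms: none
Why: Dess–Martin oxidation of a β-hydroxy ester to the β-keto ester runs under near-neutral conditions that spare the alkene, the electron-rich arene and C6.

Step 9
Reactants: 15 methyl (5S)-5-(4-bromo-2,5-dimethoxybenzyl)-4,4,6-trimethyl-3-oxohept-6-enoate
Product: 16 methyl (5S)-5-(4-bromo-2,5-dimethoxybenzyl)-2-chloro-4,4,6-trimethyl-3-oxohept-6-enoate (C2 epimers)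
Conditions: N-chlorosuccinimide (1.0 equiv), Mg(ClO4)2 (30 mol %), MeCN, 0 °C → rt
Reagents that add atoms: N-chlorosuccinimide, O=C1CCC(=O)N1Cl
Why: Lewis-acid-catalysed electrophilic α-chlorination of a 1,3-dicarbonyl compound: chelation by Mg(ClO4)2 raises the enol content so that the mild chlorine donor reacts at the active methylene far faster than at the isopropenyl group or the brominated arene, and the new labile centre is of no consequence.

Step 10
Reactants: 16 methyl (5S)-5-(4-bromo-2,5-dimethoxybenzyl)-2-chloro-4,4,6-trimethyl-3-oxohept-6-enoate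
Product: 17 methyl (4S)-4-(4-bromo-2,5-dimethoxybenzyl)-1-chloro-3,3-dimethyl-5-methylidene-2-oxocyclohexane-1-carboxylate (C1 epimers)
Conditions: Mn(OAc)3·2H2O (2.2 equiv), Cu(OAc)2·H2O (1 equiv), degassed AcOH, 40 °C
Reagents that add atoms: none
Why: Mn(OAc)3 oxidises the manganese enolate of 16 (only target C3 can enolise, since C5 is quaternary) to an electrophilic chloro keto ester radical, which adds to the unsubstituted CH2 terminus of the isopropenyl group, forging C2–C3 and leaving a tertiary radical at C1. Cu(OAc)2 captures that radical as an alkylcopper species that undergoes oxidative β-hydrogen elimination, and the monovalent copper released is re-oxidised by the second equivalent of Mn(OAc)3. The closest known reaction type is the oxidative free-radical cyclisation of unsaturated α-chloro β-keto esters with Mn(OAc)3 and Cu(OAc)2 to methylenecyclohexanones. The single ring closes in the 6-endo-trig mode, which 2-oxohex-5-enyl radicals favour and which the 1,1-disubstituted alkene and the gem-dimethyl group reinforce against 5-exo attack at the fully substituted carbon. No lasting stereocentre is made: C3 forms as an epimer mixture that steps 11 and 12 erase, and C6, neither enolisable nor among the reacting atoms, keeps its configuration. The selectivities needed are endo closure, elimination towards the methyl group (the bulky organocopper intermediate should take the most accessible and most numerous hydrogens) and a stop after two electrons, which the chlorine secures because 17 has no enolisable hydrogen left, while the methyl ethers keep the arene oxygens from trapping C1.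

Step 11
Reactants: 17 methyl (4S)-4-(4-bromo-2,5-dimethoxybenzyl)-1-chloro-3,3-dimethyl-5-methylidene-2-oxocyclohexane-1-carboxylate
Product: 18 methyl (4S)-4-(4-bromo-2,5-dimethoxybenzyl)-3,3-dimethyl-5-methylidene-2-oxocyclohexane-1-carboxylate (C1 labile)
Conditions: Zn, AcOH, rt
Reagents that add atoms: none
Why: Reductive dehalogenation of an α-halo β-dicarbonyl compound: Zn inserts into the activated C–Cl bond, the zinc enolate is protonated by AcOH, and the aryl bromide, the ester and the unactivated alkene are not reduced under these conditions.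

Step 12
Reactants: 18 methyl (4S)-4-(4-bromo-2,5-dimethoxybenzyl)-3,3-dimethyl-5-methylidene-2-oxocyclohexane-1-carboxylate
Product: 19 (3S)-3-(4-bromo-2,5-dimethoxybenzyl)-2,2-dimethyl-4-methylidenecyclohexan-1-one
Conditions: LiCl, H2O, DMSO, 140 °C
Reagents that add atoms: none
Why: Krapcho dealkoxycarbonylation: chloride demethylates the ester, the β-keto carboxylate loses CO2 and the enolate is protonated by water, all under neutral conditions that should neither move the exocyclic alkene nor affect C6, which quaternary C5 insulates from the ketone.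

Step 13
Reactants: 19 (3S)-3-(4-bromo-2,5-dimethoxybenzyl)-2,2-dimethyl-4-methylidenecyclohexan-1-one
Product: 20 (1S,3S)-3-(4-bromo-2,5-dimethoxybenzyl)-2,2-dimethyl-4-methylidenecyclohexan-1-ol
Conditions: KBH(s-Bu)3, THF, −78 → 0 °C; then NaOH, H2O2, 0 °C
Reagents that add atoms: none
Why: Substrate-controlled reduction with a bulky trialkylborohydride: hydride should arrive along the equatorial trajectory of the chair that holds the C6 benzyl group equatorial (the flipped chair would push the new C–O bond into a syn-axial clash with that group), giving the axial C4 alcohol trans to the benzyl group, as is usual for cyclohexanones next to a gem-dimethyl carbon.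

Step 14
Reactants: 20 (1S,3S)-3-(4-bromo-2,5-dimethoxybenzyl)-2,2-dimethyl-4-methylidenecyclohexan-1-ol
Product: 21 1-bromo-4-{[(1S,3R)-3-bromo-2,2-dimethyl-6-methylidenecyclohexyl]methyl}-2,5-dimethoxybenzene
Conditions: CBr4, P(n-C8H17)3, 2,6-di-tert-butyl-4-methylpyridine, toluene, 70 °C
Reagents that add atoms: tetrabromomethane, BrC(Br)(Br)Br
Why: Appel-type bromination: bromide displaces the alkoxyphosphonium group by SN2 with inversion, turning the axial C–O bond into the equatorial C4–Br bond cis to the benzyl group (R), and the trialkylphosphine in warm toluene is the variant established for secondary alcohols beside a quaternary carbon, with the hindered pyridine keeping HBr away from the exocyclic alkene.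

Step 15
Reactants: 21 1-bromo-4-{[(1S,3R)-3-bromo-2,2-dimethyl-6-methylidenecyclohexyl]methyl}-2,5-dimethoxybenzene
Product: 23 cyclocymopol (2-bromo-5-{[(1S,3R)-3-bromo-2,2-dimethyl-6-methylidenecyclohexyl]methyl}benzene-1,4-diol), via bromoquinone 22 (not isolated)
Conditions: (NH4)2Ce(NO3)6 (2.5 equiv), MeCN/H2O, 0 °C; extraction into EtOAc, then aq Na2S2O4, rt
Reagents that add atoms: water, O
Why: Oxidative demethylation of a hydroquinone dimethyl ether by tetravalent cerium (the quinone oxygens come from water) followed by dithionite reduction frees both phenols without the Lewis or Brønsted acids that would isomerise the exocyclic alkene or ionise the secondary bromide, and neither stereocentre is involved.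

Compound list
1 | 1,4-dibromo-2,5-dimethoxybenzene | COc1cc(Br)c(OC)cc1Br | starting material
2 | allyl bromide | C=CCBr | starting material
3 | (4-bromo-2,5-dimethoxyphenyl)lithium | [Li]c1cc(OC)c(Br)cc1OC | intermediate
4 | 1-allyl-4-bromo-2,5-dimethoxybenzene | C=CCc1cc(OC)c(Br)cc1OC | intermediate
5 | allyl methyl carbonate | C=CCOC(=O)OC | starting material
6 | (E)-4-(4-bromo-2,5-dimethoxyphenyl)but-2-en-1-yl methyl carbonate | COC(=O)OC/C=C/Cc1cc(OC)c(Br)cc1OC | intermediate
7 | 1-methoxy-2-methyl-1-(trimethylsilyloxy)propene | COC(O[Si](C)(C)C)=C(C)C | starting material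
8 | methyl (3S)-3-(4-bromo-2,5-dimethoxybenzyl)-2,2-dimethylpent-4-enoate | COC(=O)C(C)(C)[C@@H](Cc1cc(OC)c(Br)cc1OC)C=C | intermediate
9 | methyl (3R)-3-(4-bromo-2,5-dimethoxybenzyl)-2,2-dimethyl-4-oxopentanoate | COC(=O)C(C)(C)[C@@H](Cc1cc(OC)c(Br)cc1OC)C(C)=O | intermediate
10 | methyl (3S)-3-(4-bromo-2,5-dimethoxybenzyl)-2,2,4-trimethylpent-4-enoate | COC(=O)C(C)(C)[C@@H](Cc1cc(OC)c(Br)cc1OC)C(C)=C | intermediate
11 | (3S)-3-(4-bromo-2,5-dimethoxybenzyl)-2,2,4-trimethylpent-4-enal | O=CC(C)(C)[C@@H](Cc1cc(OC)c(Br)cc1OC)C(C)=C | intermediate
12 | methyl acetate | COC(C)=O | starting material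
13 | lithium enolate of methyl acetate | C=C(OC)O[Li] | intermediate
14 | methyl (5S)-5-(4-bromo-2,5-dimethoxybenzyl)-3-hydroxy-4,4,6-trimethylhept-6-enoate (C3 epimers) | COC(=O)CC(O)C(C)(C)[C@@H](Cc1cc(OC)c(Br)cc1OC)C(C)=C | intermediate
15 | methyl (5S)-5-(4-bromo-2,5-dimethoxybenzyl)-4,4,6-trimethyl-3-oxohept-6-enoate | COC(=O)CC(=O)C(C)(C)[C@@H](Cc1cc(OC)c(Br)cc1OC)C(C)=C | intermediate
16 | methyl (5S)-5-(4-bromo-2,5-dimethoxybenzyl)-2-chloro-4,4,6-trimethyl-3-oxohept-6-enoate (C2 epimers) | COC(=O)C(Cl)C(=O)C(C)(C)[C@@H](Cc1cc(OC)c(Br)cc1OC)C(C)=C | intermediate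
17 | methyl (4S)-4-(4-bromo-2,5-dimethoxybenzyl)-1-chloro-3,3-dimethyl-5-methylidene-2-oxocyclohexane-1-carboxylate (C1 epimers) | C=C1CC(Cl)(C(=O)OC)C(=O)C(C)(C)[C@H]1Cc1cc(OC)c(Br)cc1OC | intermediate
18 | methyl (4S)-4-(4-bromo-2,5-dimethoxybenzyl)-3,3-dimethyl-5-methylidene-2-oxocyclohexane-1-carboxylate (C1 labile) | C=C1CC(C(=O)OC)C(=O)C(C)(C)[C@H]1Cc1cc(OC)c(Br)cc1OC | intermediate
19 | (3S)-3-(4-bromo-2,5-dimethoxybenzyl)-2,2-dimethyl-4-methylidenecyclohexan-1-one | C=C1CCC(=O)C(C)(C)[C@H]1Cc1cc(OC)c(Br)cc1OC | intermediate
20 | (1S,3S)-3-(4-bromo-2,5-dimethoxybenzyl)-2,2-dimethyl-4-methylidenecyclohexan-1-ol | C=C1CC[C@H](O)C(C)(C)[C@H]1Cc1cc(OC)c(Br)cc1OC | intermediate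
21 | 1-bromo-4-{[(1S,3R)-3-bromo-2,2-dimethyl-6-methylidenecyclohexyl]methyl}-2,5-dimethoxybenzene | C=C1CC[C@@H](Br)C(C)(C)[C@H]1Cc1cc(OC)c(Br)cc1OC | intermediate
22 | 2-bromo-5-{[(1S,3R)-3-bromo-2,2-dimethyl-6-methylidenecyclohexyl]methyl}cyclohexa-2,5-diene-1,4-dione | C=C1CC[C@@H](Br)C(C)(C)[C@H]1CC1=CC(=O)C(Br)=CC1=O | intermediate
23 | cyclocymopol, 2-bromo-5-{[(1S,3R)-3-bromo-2,2-dimethyl-6-methylidenecyclohexyl]methyl}benzene-1,4-diol | C=C1CC[C@@H](Br)C(C)(C)[C@H]1Cc1cc(O)c(Br)cc1O | target

Total step count: 15. Longest linear sequence: 15 steps (1 to 23).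

Steps most likely to fail

(a) Step 10.
- **Risk:** the copper-mediated elimination may take a ring hydrogen instead of a methyl hydrogen. Oxidation of the hindered chloro keto ester may be sluggish. Electron transfer from the dimethoxyarene may compete.
- **Fallback:** it separates ring closure from alkene formation, sets out from 15 and comes back at 18, so that steps 9 to 11 fall away.
  - NaH in THF and then PhSeCl at −78 °C should give the α-phenylselanyl β-keto ester F1.
  - Irradiation with a tungsten lamp in benzene starts a phenylselenide group-transfer radical chain. The same C3 radical closes 6-endo, and the tertiary C1 radical abstracts PhSe from F1, giving the tertiary selenide F2.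
  - H2O2 in CH2Cl2 with pyridine gives the selenoxide F3. Its syn elimination, which is geometrically difficult towards ring hydrogens of a cyclohexane, should use the freely rotating methyl group and deliver 18.

(b) Step 14.
- **Risk:** substitution at a secondary carbon beside quaternary C5 is slow. Anti elimination of the axial C3 hydrogen or migration of the antiperiplanar axial C5 methyl group may outrun it.
- **Fallback:** it separates activation from displacement, sets out from 20 and comes back at 21.
  - Chloromethanesulfonyl chloride and pyridine at 0 °C should give the chloromethanesulfonate F4, a leaving group designed for inversion of hindered secondary alcohols.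
  - F4 is then displaced by LiBr in DMF at about 50 °C. Solvent, counter-ion and temperature can be tuned there without any phosphorus species present.

(c) Step 13.
- **Risk:** facial selectivity may be poor. The flipped chair with an axial benzyl group relieves allylic strain against C1=CH2 and gauche contacts with the C5 methyl groups, and it would present the opposite face to the hydride.
- **Fallback:** it replaces substrate control by reagent control, sets out from 19 and comes back at 20.
  - A Corey–Bakshi–Shibata reduction with (R)-2-methyl-CBS-oxazaborolidine and catecholborane in toluene at −40 °C distinguishes the CMe2 flank from the CH2 flank of the ketone and should give the 1S alcohol whatever the ring conformation.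
  - Catecholborane leaves the alkene alone at this temperature.
  - No new compound arises (entry F0).

Further compounds
F1 | step 10 | methyl (5S)-5-(4-bromo-2,5-dimethoxybenzyl)-4,4,6-trimethyl-3-oxo-2-(phenylselanyl)hept-6-enoate (C2 epimers) | COC(=O)C([Se]c1ccccc1)C(=O)C(C)(C)[C@@H](Cc1cc(OC)c(Br)cc1OC)C(C)=C
F2 | step 10 | methyl (4R)-4-(4-bromo-2,5-dimethoxybenzyl)-3,3,5-trimethyl-2-oxo-5-(phenylselanyl)cyclohexane-1-carboxylate (C1 and C5 epimers) | CC1([Se]c2ccccc2)CC(C(=O)OC)C(=O)C(C)(C)[C@H]1Cc1cc(OC)c(Br)cc1OC
F3 | step 10 | methyl (4R)-4-(4-bromo-2,5-dimethoxybenzyl)-3,3,5-trimethyl-2-oxo-5-(phenylseleninyl)cyclohexane-1-carboxylate | CC1([Se](=O)c2ccccc2)CC(C(=O)OC)C(=O)C(C)(C)[C@H]1Cc1cc(OC)c(Br)cc1OC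
F4 | step 14 | (1S,3S)-3-(4-bromo-2,5-dimethoxybenzyl)-2,2-dimethyl-4-methylidenecyclohexyl chloromethanesulfonate | C=C1CC[C@H](OS(=O)(=O)CCl)C(C)(C)[C@H]1Cc1cc(OC)c(Br)cc1OC
F0 | step 13 | none | none
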